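**Retrosynthetic overview**

1. Target 13 ⇐ tetradeca-O-benzyl trimer 12 (H2/Pd at the end) ⇐ 11, in which the lower unit is a flavan-3,4-diol whose extra C4–OH is removed by ionic hydrogenation.
2. Key disconnection: the pyran ring of the lower (catechin) unit, bonds C4–C4a and O1–C2, by a [3+3] annulation of the dimer-phenol 6 with the C3 building block (2R,3S)-epoxy aldehyde 9.
3. 6 ⇐ dimeric C4 acetal 4 + 3,5-bis(benzyloxy)phenol 5 (Friedel–Crafts); 4 ⇐ self-condensation of the C4 acetal 3 ⇐ (+)-gallocatechin 1; 9 ⇐ 3,4-bis(benzyloxy)benzaldehyde 7 in two steps.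
4. Ring order: the two upper pyran rings come intact from 1; the bond top C4–middle C8 is made first, then the bond middle C4–aryl carbon of the future lower A ring, and the lower pyran ring last.
5. Enabling feature: in ring A of the lower unit, O1 sits on C8a next to C4a, so without the pyran ring this pair is one free phenol OH with one open ortho CH (a 1,3-C,O-dinucleophile). C4/C3/C2 map onto the aldehyde carbon and the two carbons of a trans epoxide, whose anti opening at the benzylic carbon (activated by the 3,4-dioxygenated B ring) gives the 2,3-trans (2R,3S) pair.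

Key step: step 7

Remark: (+)-gallocatechin (2R,3S) is taken as a commercial starting material. The O-bearing C4 of 3, 4, 10 and 11 is expected as an epimer mixture and is written without configuration, because this centre is ionised or reduced later.

**Route**

Step 1
Reactants: 1 (+)-gallocatechin
Product: 2 5,7,3',4',5'-penta-O-benzyl-(+)-gallocatechin
Conditions: BnBr (5.5 equiv), K2CO3, DMF, 0 °C → rt, under Ar
Reagents that add atoms: benzyl bromide, BrCc1ccccc1
Why: Williamson ether synthesis; carbonate deprotonates only the five phenols, so the aliphatic 3-OH stays free, and the low temperature should avoid epimerisation at C2.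

Step 2
Reactants: 2 5,7,3',4',5'-penta-O-benzyl-(+)-gallocatechin
Product: 3 (2R,3S)-5,7,3',4',5'-penta-O-benzyl-4-(2-ethoxyethoxy)gallocatechin
Conditions: DDQ (2 equiv), 2-ethoxyethanol (5 equiv), CH2Cl2, rt
Reagents that add atoms: 2-ethoxyethanol, CCOCCO
Why: DDQ benzylic oxidation; hydride abstraction from C4 gives the flavan-4-yl cation stabilised by O1 and the 5- and 7-benzyloxy groups, and the alcohol traps it as the C4 acetal-type ether.

Step 3
Reactants: 3 (2R,3S)-5,7,3',4',5'-penta-O-benzyl-4-(2-ethoxyethoxy)gallocatechin (two molecules)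
Product: 4 deca-O-benzyl-gallocatechin-(4α→8)-4-(2-ethoxyethoxy)gallocatechin
Conditions: Zn(OTf)2 (0.5 equiv), CH2Cl2, 0 °C → rt, stopped at partial conversion, 3 recovered
Reagents that add atoms: none
Why: Lewis acid-mediated Friedel–Crafts self-condensation; C8 of one molecule attacks the C4 cation of the other anti to its C3–OH, which sets the new C4 centre 3,4-trans (4α), while the product keeps its own C4 ether as the handle for the next coupling.

Step 4
Reactants: 4 deca-O-benzyl-gallocatechin-(4α→8)-4-(2-ethoxyethoxy)gallocatechin; 5 3,5-bis(benzyloxy)phenol (3 equiv)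
Product: 6 2-[deca-O-benzyl-gallocatechin-(4α→8)-gallocatechin-4α-yl]-3,5-bis(benzyloxy)phenol
Conditions: TMSOTf (10 mol%), CH2Cl2, −78 → −40 °C
Reagents that add atoms: none
Why: Friedel–Crafts arylation of the flavan-4-yl cation; attack anti to the C3–OH sets the middle-unit C4 3,4-trans (4α), and the carbon ortho to the phenol OH of 5 should react because the carbon between the two benzyloxy groups is shielded.

Step 5
Reactants: 7 3,4-bis(benzyloxy)benzaldehyde
Product: 8 (E)-3-[3,4-bis(benzyloxy)phenyl]prop-2-enal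
Conditions: Ph3P=CHCHO (1.2 equiv), toluene, 80 °C
Reagents that add atoms: (triphenylphosphoranylidene)acetaldehyde, O=CC=P(c1ccccc1)(c1ccccc1)c1ccccc1
Why: Wittig olefination with a stabilised ylide, which should give the (E)-enal.

Step 6
Reactants: 8 (E)-3-[3,4-bis(benzyloxy)phenyl]prop-2-enal
Product: 9 (2R,3S)-3-[3,4-bis(benzyloxy)phenyl]oxirane-2-carbaldehyde
Conditions: 35% aq. H2O2 (1.3 equiv), (R)-2-[bis(3,5-bis(trifluoromethyl)phenyl)(trimethylsilyloxy)methyl]pyrrolidine (10 mol%), CH2Cl2, rt; used at once after a short Et3N-deactivated silica plug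
Reagents that add atoms: hydrogen peroxide, OO
Why: organocatalytic Weitz–Scheffer-type epoxidation through iminium and enamine intermediates; the peroxide adds to the β-carbon on the face left open by the bulky silyloxydiarylmethyl group and the enamine closes onto the O–O bond, which should set both centres as the trans (2R,3S) epoxide.

Step 7
Reactants: 6 2-[deca-O-benzyl-gallocatechin-(4α→8)-gallocatechin-4α-yl]-3,5-bis(benzyloxy)phenol; 9 (2R,3S)-3-[3,4-bis(benzyloxy)phenyl]oxirane-2-carbaldehyde (1.5 equiv)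
Product: 11 tetradeca-O-benzyl-gallocatechin-(4α→8)-gallocatechin-(4α→8)-4-hydroxycatechin, via titanium-bound epoxy alcohol 10 (not isolated)
Conditions: Ti(OiPr)4 (3.3 equiv), toluene, rt, then iPrOH stripped; 9, CH2Cl2, −20 °C → rt; aq. Rochelle salt
Reagents that add atoms: none
Why: Proposed new method: ligand exchange turns the only phenol of 6 into an aryloxytitanium triisopropoxide, aldehyde 9 binds to the same Ti and is attacked through a six-membered chelate by the one free carbon ortho to that oxygen (future C4a) to give the Ti-bound 2,3-epoxy alcohol 10 (C4–C4a bond), after which the Ti-bound phenoxide oxygen (future O1) opens the epoxide at its benzylic carbon (future C2) with inversion (O1–C2 bond). The closest known reaction types are the ortho-specific hydroxyalkylation of titanium and magnesium phenoxides with α-oxygenated aldehydes, the Ti(OiPr)4-mediated C3-selective opening of 2,3-epoxy alcohols and the 6-endo cyclisation of ortho-hydroxyaryl aryl-epoxides to trans-flavan-3-ols; their merger into a one-pot [3+3] annulation of a phenol with an epoxy aldehyde has not been shown. The one ring closed is the pyran ring of the lower unit, by a 6-endo-tet epoxide opening. C3 is carried over unchanged from 9 (set by the catalyst of step 6), C2 is set by stereospecific SN2 inversion at the (3S) epoxide carbon so that the trans epoxide gives the 2,3-trans (2R,3S) pair, and the C4 carbinol is not controlled because step 8 removes it. The step needs C- instead of O-alkylation at the position ortho and not para to the phenol oxygen, which the Ti template and the single free phenol OH secure, and it needs 6-endo instead of 5-exo opening, which the charge-stabilising 3,4-bis(benzyloxy)phenyl group on C2 and the Ti bridge between the C4 alkoxide and the epoxide oxygen secure. Should the phenoxide open the epoxide of 9 first, ring closure of the aldehyde onto the ortho carbon leads to the same product 11.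

Step 8
Reactants: 11 tetradeca-O-benzyl-gallocatechin-(4α→8)-gallocatechin-(4α→8)-4-hydroxycatechin
Product: 12 tetradeca-O-benzyl-prodelphinidin C2
Conditions: Et3SiH (5 equiv), TMSOTf (20 mol%), CH2Cl2, −78 → −40 °C
Reagents that add atoms: none
Why: ionic hydrogenation; the C4–OH on the 5,7-dioxygenated A ring ionises under the same mild activation as in steps 3 and 4 and the cation is reduced by the silane, while C2, C3 and the interflavan bonds should stay untouched at this temperature.

Step 9
Reactants: 12 tetradeca-O-benzyl-prodelphinidin C2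
Product: 13 prodelphinidin C2
Conditions: H2 (1 atm), 20% Pd(OH)2/C, THF/MeOH/H2O, rt; filtration under Ar, lyophilisation
Reagents that add atoms: none
Why: catalytic hydrogenolysis of the fourteen aryl benzyl ethers under neutral conditions, which should leave the C2–O1 bonds and the diarylmethine C4 centres intact.

**Compound list**

1 | (+)-gallocatechin, (2R,3S)-2-(3,4,5-trihydroxyphenyl)chromane-3,5,7-triol | Oc1cc(O)c2c(c1)O[C@H](c1cc(O)c(O)c(O)c1)[C@@H](O)C2 | starting material

2 | 5,7,3',4',5'-penta-O-benzyl-(+)-gallocatechin (3-OH free) | c1ccc(cc1)COc1cc(OCc3ccccc3)c2c(c1)O[C@H](c1cc(OCc3ccccc3)c(OCc3ccccc3)c(OCc3ccccc3)c1)[C@@H](O)C2 | intermediate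

3 | (2R,3S)-5,7,3',4',5'-penta-O-benzyl-4-(2-ethoxyethoxy)gallocatechin (C4 epimers) | c1ccc(cc1)COc1cc(OCc3ccccc3)c2c(c1)O[C@H](c1cc(OCc3ccccc3)c(OCc3ccccc3)c(OCc3ccccc3)c1)[C@@H](O)C2OCCOCC | intermediate

4 | deca-O-benzyl-gallocatechin-(4α→8)-4-(2-ethoxyethoxy)gallocatechin (both 3-OH free; ether-bearing C4 of the lower unit as epimers) | c1ccc(cc1)COc1cc(OCc3ccccc3)c2c(c1)O[C@H](c1cc(OCc3ccccc3)c(OCc3ccccc3)c(OCc3ccccc3)c1)[C@@H](O)[C@@H]2c1c(OCc3ccccc3)cc(OCc3ccccc3)c2c1O[C@H](c1cc(OCc3ccccc3)c(OCc3ccccc3)c(OCc3ccccc3)c1)[C@@H](O)C2OCCOCC | intermediate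

5 | 3,5-bis(benzyloxy)phenol | Oc1cc(OCc2ccccc2)cc(OCc2ccccc2)c1 | starting material

6 | 2-[deca-O-benzyl-gallocatechin-(4α→8)-gallocatechin-4α-yl]-3,5-bis(benzyloxy)phenol (one free phenol OH, two free 3-OH) | c1ccc(cc1)COc1cc(OCc3ccccc3)c2c(c1)O[C@H](c1cc(OCc3ccccc3)c(OCc3ccccc3)c(OCc3ccccc3)c1)[C@@H](O)[C@@H]2c1c(OCc3ccccc3)cc(OCc3ccccc3)c2c1O[C@H](c1cc(OCc3ccccc3)c(OCc3ccccc3)c(OCc3ccccc3)c1)[C@@H](O)[C@@H]2c1c(OCc3ccccc3)cc(OCc3ccccc3)cc1O | intermediate

7 | 3,4-bis(benzyloxy)benzaldehyde | O=Cc1ccc(OCc2ccccc2)c(OCc2ccccc2)c1 | starting material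

8 | (E)-3-[3,4-bis(benzyloxy)phenyl]prop-2-enal | O=C/C=C/c1ccc(OCc2ccccc2)c(OCc2ccccc2)c1 | intermediate

9 | (2R,3S)-3-[3,4-bis(benzyloxy)phenyl]oxirane-2-carbaldehyde (trans) | O=C[C@@H]1O[C@H]1c1ccc(OCc2ccccc2)c(OCc2ccccc2)c1 | intermediate

10 | ortho-hydroxyalkylation adduct: phenol 6 carrying, at the carbon ortho to its OH, a 1-hydroxy-2,3-epoxy-3-[3,4-bis(benzyloxy)phenyl]propyl group (trans epoxide from 9, carbinol epimers; shown as the free alcohol) | c1ccc(cc1)COc1cc(OCc3ccccc3)c2c(c1)O[C@H](c1cc(OCc3ccccc3)c(OCc3ccccc3)c(OCc3ccccc3)c1)[C@@H](O)[C@@H]2c1c(OCc3ccccc3)cc(OCc3ccccc3)c2c1O[C@H](c1cc(OCc3ccccc3)c(OCc3ccccc3)c(OCc3ccccc3)c1)[C@@H](O)[C@@H]2c1c(OCc3ccccc3)cc(OCc3ccccc3)c(C(O)[C@@H]3O[C@H]3c3ccc(OCc4ccccc4)c(OCc4ccccc4)c3)c1O | intermediate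

11 | tetradeca-O-benzyl-gallocatechin-(4α→8)-gallocatechin-(4α→8)-4-hydroxycatechin (lower unit a (2R,3S)-flavan-3,4-diol, C4 epimers) | c1ccc(cc1)COc1cc(OCc3ccccc3)c2c(c1)O[C@H](c1cc(OCc3ccccc3)c(OCc3ccccc3)c(OCc3ccccc3)c1)[C@@H](O)[C@@H]2c1c(OCc3ccccc3)cc(OCc3ccccc3)c2c1O[C@H](c1cc(OCc3ccccc3)c(OCc3ccccc3)c(OCc3ccccc3)c1)[C@@H](O)[C@@H]2c1c(OCc3ccccc3)cc(OCc3ccccc3)c2c1O[C@H](c1ccc(OCc3ccccc3)c(OCc3ccccc3)c1)[C@@H](O)C2O | intermediate

12 | tetradeca-O-benzyl-prodelphinidin C2 (three 3-OH free) | c1ccc(cc1)COc1cc(OCc3ccccc3)c2c(c1)O[C@H](c1cc(OCc3ccccc3)c(OCc3ccccc3)c(OCc3ccccc3)c1)[C@@H](O)[C@@H]2c1c(OCc3ccccc3)cc(OCc3ccccc3)c2c1O[C@H](c1cc(OCc3ccccc3)c(OCc3ccccc3)c(OCc3ccccc3)c1)[C@@H](O)[C@@H]2c1c(OCc3ccccc3)cc(OCc3ccccc3)c2c1O[C@H](c1ccc(OCc3ccccc3)c(OCc3ccccc3)c1)[C@@H](O)C2 | intermediate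

13 | prodelphinidin C2, gallocatechin-(4α→8)-gallocatechin-(4α→8)-catechin | Oc1cc(O)c2c(c1)O[C@H](c1cc(O)c(O)c(O)c1)[C@@H](O)[C@@H]2c1c(O)cc(O)c2c1O[C@H](c1cc(O)c(O)c(O)c1)[C@@H](O)[C@@H]2c1c(O)cc(O)c2c1O[C@H](c1ccc(O)c(O)c1)[C@@H](O)C2 | target

**Step count**

Total step count: 9. Longest linear sequence: 7 steps (steps 1, 2, 3, 4, 7, 8, 9).

**Steps most likely to fail**

Step 7 (proposed new method). What may go wrong: opening or rearrangement of the electron-rich aryl epoxide by the Lewis acid before the C–C bond forms, closure in the 5-exo mode, migration of the epoxide in 10 (Payne type), or no attack at the hindered phenoxide. The fallback uses known chemistry, sets out from 4 and comes back at 12. It gives up the annulation and forms the lower interflavan bond instead. Commercial (+)-catechin is benzylated (BnBr, K2CO3, DMF) to 5,7,3',4'-tetra-O-benzyl-(+)-catechin F1. Compound 4 and an excess of F1 are then treated with TMSOTf (cat.) in CH2Cl2 at −78 °C, so that C8 of F1 captures the middle-unit C4 cation anti to the C3–OH. This Friedel–Crafts coupling should give 12 directly, and steps 5 to 8 are then not needed.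

Step 3. What may go wrong: chain growth beyond the dimer, loss of the terminal C4 ether, and some 4→6 coupling. The fallback sets out from 3 and comes back at 6, and replaces self-condensation by orthogonal activation of two different C4 leaving groups. Part of 3 is converted with 2,6-dimethylbenzenethiol and BF3·OEt2 (CH2Cl2, −78 °C) into the C4 thioether (2R,3R)-5,7,3',4',5'-penta-O-benzyl-4-(2,6-dimethylphenylthio)gallocatechin F2. An excess of F2 is then coupled through its C8 with 3 under BF3·OEt2 at −78 °C, conditions that ionise the C4 ether but not the thioether. This should give deca-O-benzyl-gallocatechin-(4α→8)-4-(2,6-dimethylphenylthio)gallocatechin F3. The thioether of F3 is finally activated with AgBF4 (THF, 0 °C) in the presence of 5 to give 6.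

Step 4. What may go wrong: poor positional selectivity on 5 (attack at the carbon para to the OH, between the two benzyloxy groups) and double arylation of 5. The fallback sets out from 4 and comes back at 6, and removes the positional question by using a C3-symmetric nucleophile. Compound 4 is coupled with an excess of phloroglucinol (TMSOTf cat., THF/CH2Cl2, −40 °C), which can give only one C-adduct, 2-[deca-O-benzyl-gallocatechin-(4α→8)-gallocatechin-4α-yl]benzene-1,3,5-triol F4. Controlled benzylation of F4 (BnBr 2.1 equiv, K2CO3, acetone, rt) should then etherify the unhindered para OH and one of the two equivalent, hindered ortho OH groups, which is compound 6.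

**Further compounds**

F1 | step 7 | 5,7,3',4'-tetra-O-benzyl-(+)-catechin | c1ccc(cc1)COc1cc(OCc3ccccc3)c2c(c1)O[C@H](c1ccc(OCc3ccccc3)c(OCc3ccccc3)c1)[C@@H](O)C2

F2 | step 3 | (2R,3R)-5,7,3',4',5'-penta-O-benzyl-4-(2,6-dimethylphenylthio)gallocatechin (C4 epimers) | c1ccc(cc1)COc1cc(OCc3ccccc3)c2c(c1)O[C@H](c1cc(OCc3ccccc3)c(OCc3ccccc3)c(OCc3ccccc3)c1)[C@@H](O)C2Sc1c(C)cccc1C

F3 | step 3 | deca-O-benzyl-gallocatechin-(4α→8)-4-(2,6-dimethylphenylthio)gallocatechin (thioether carbon as epimers) | c1ccc(cc1)COc1cc(OCc3ccccc3)c2c(c1)O[C@H](c1cc(OCc3ccccc3)c(OCc3ccccc3)c(OCc3ccccc3)c1)[C@@H](O)[C@@H]2c1c(OCc3ccccc3)cc(OCc3ccccc3)c2c1O[C@H](c1cc(OCc3ccccc3)c(OCc3ccccc3)c(OCc3ccccc3)c1)[C@@H](O)C2Sc1c(C)cccc1C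

F4 | step 4 | 2-[deca-O-benzyl-gallocatechin-(4α→8)-gallocatechin-4α-yl]benzene-1,3,5-triol | c1ccc(cc1)COc1cc(OCc3ccccc3)c2c(c1)O[C@H](c1cc(OCc3ccccc3)c(OCc3ccccc3)c(OCc3ccccc3)c1)[C@@H](O)[C@@H]2c1c(OCc3ccccc3)cc(OCc3ccccc3)c2c1O[C@H](c1cc(OCc3ccccc3)c(OCc3ccccc3)c(OCc3ccccc3)c1)[C@@H](O)[C@@H]2c1c(O)cc(O)cc1O
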